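Readings and results come from a simulation for substances that don't exist, noise included.

I cannot read either flask off the runs so far, since none pairs c(starting material) 0.062 M with c(target) 1.24 mM, and the latest reading stands at 6.00 h, earlier than the 10 h of dusk. Yet the decision on the next flask needs such a reading: with this charge, do I stop at 5.0 h, as in dawn, or leave it until 10 h, as in dusk?

| flask | starting material | target | remark | time |
|---|---|---|---|---|
| gamma | 0.042 M | 1.24 mM | run made earlier |  |
| zeta | 0.093 M | 1.24 mM | run made earlier |  |
| epsilon | 0.062 M | 2.5 mM | run made earlier |  |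
| dawn | 0.062 M | 1.24 mM |  | 5.0 h |
| dusk | 0.062 M | 1.24 mM |  | 10 h |

| run | time / h | target / % | starting material / % |
|---|---|---|---|
| gamma | 0.833 | 76.1 | 2.6 |
| gamma | 1.50 | 82.9 | 1.5 |
| gamma | 2.50 | 82.9 | 0.5 |
| gamma | 3.00 | 81.2 | 0.2 |
| gamma | 4.00 | 76.8 | 1.2 |
| gamma | 5.00 | 71.5 | 0 |
| gamma | 6.00 | 66.6 | 0.9 |
| zeta | 0.333 | 79.4 | 1.7 |
| zeta | 1.00 | 85.6 | 0.7 |
| zeta | 1.50 | 86.8 | 0.5 |
| zeta | 2.50 | 83.6 | 1.0 |
| zeta | 4.00 | 75.0 | 0 |
| zeta | 5.00 | 69.0 | 0 |
| zeta | 6.00 | 63.4 | 0 |
| epsilon | 0.500 | 82.3 | 0.8 |
| epsilon | 1.50 | 86.5 | 0.6 |
| epsilon | 3.00 | 81.6 | 0 |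
| epsilon | 4.00 | 76.3 | 0.2 |
| epsilon | 6.00 | 65.8 | 0.6 |

(standard deviation of a reading: 0.5 percentage points)

- the numbers in the tables scatter with a standard deviation of 0.5 percentage points
- steps thought possible: starting material + target -> 2 target; starting material -> target; starting material <-> dormant form; target -> over-reaction product

- which of the two there is more of at the end, dawn (target / over-reaction product)
- which of the two there is more of at the end, dusk (target / over-reaction product)
- amount of target at the end, in percent of the starting material charged, dawn
- amount of target at the end, in percent of the starting material charged, dusk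

The readings show two rates competing. Across the flat stretch of gamma, 82.9 % at 1.50 h and 82.9 % at 2.50 h, the gain and the loss of target look level, and as the gain dies the net fall becomes the loss itself, so I want a tail where starting material reads zero. Zeta offers one: from 4.00 h to 6.00 h its starting material reads 0 % while its target goes from 75.0 % to 63.4 %, which gives 0.0840 h⁻¹ for the tail constant, the logarithmic fall of target per hour once its gain has ended (a first-order rate constant), or a half-life of 8.25 h.

For dawn I take the middle of the gamma and zeta readings at 5.00 h, whose charges bracket its own, which gives 70.2 %. Carrying that forward 5.00 h with the tail constant gives 46.2 % for dusk, and charge plus seed, if I take starting material and dormant form as used up by then, leaves an estimated 55.8 % as over-reaction product, more than the target. Waiting costs 24 percentage points of target, so I stop at 5.0 h.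

The forecast, which reasons that “The target falls steadily after its peak.”, gives 70.3 % with more target at dawn and 46.8 % with more over-reaction product at dusk, its dusk figure a little above mine.

The flask gives 70.0 % of target at dawn and 46.4 % at dusk.

    starting material + target → 2 target (k = 370 M⁻¹ h⁻¹)
    starting material → target (k = 0.0200 h⁻¹)
    starting material ⇌ dormant form (K = 1.90, k = 2.20 h⁻¹)
    target → over-reaction product (k = 0.0830 h⁻¹)

Dusk has not come to rest at 10 h: starting material and dormant form stand at 0 % and 0 %, but target still holds 46.4 %. The tail constant carries dawn's 70.0 % to 19.9 % at 20.0 h, and dawn, read at that time, holds 20.2 %. Carried from dusk's 46.4 % to ten times the time, it leaves 0.0241 % of target, and dusk, left that long, holds 0.0264 %. Over-reaction product climbs from 55.6 % to 102 % at 100 h.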